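## The problem

Compound 23 is two benzophenones held together by a single CH2 group. Rings A and C are the same 2,6-dihydroxy-4-methoxybenzoyl unit, and the methylene joins the one carbon of each that lies between a hydroxyl and the methoxyl. Ring B is a 2,4-dihydroxy-6-methylphenyl group and ring D is the same orcinol ring with its ortho oxygen methylated. The two halves therefore differ by one O-methyl group, and the bridge has to join two nearly identical nucleophiles without giving the two symmetrical dimers. There is no stereocentre in 23. The only ones met on the way are the carbinol carbons of diarylmethanol intermediates, formed racemic and erased by oxidation, so the difficulty is regiochemical throughout. Each carbonyl carbon sits between four ortho substituents, which argues for addition of an aryl–metal to an aldehyde followed by oxidation and against acylation chemistry. Ten oxygens sit on the rings, seven as free phenols. Rings B and D must stay silent while rings A and C react at the bridging stage, and ring D needs its chelated ortho oxygen methylated while the more acidic para oxygen stays free, the reverse of what direct alkylation of an acylorcinol delivers. The diarylmethane link between two acylphloroglucinol rings can fragment in base through an ortho-quinone methide and recombine to symmetrical dimers, the phenoxides are air-sensitive, and a 2-hydroxy-2'-methoxybenzophenone can close to a xanthone under forcing base. The bridge is therefore made late and the last step kept mild and buffered. What opens ring D to a short construction is that its ketone-bearing carbon C1' has C6'–CH3 on one side and C2'–OCH3 on the other, with the remaining oxygen at C4'. A methyl and a ketone carbon on adjacent carbons next to a methoxy group is what a 3-methoxyaryne leaves after taking a carbon nucleophile at the carbon remote from oxygen and a carbon electrophile at the carbon beside it.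

## Retrosynthesis

**23 ⇒ 22.** Three O–Si bonds are cut. The phenols of rings B and D are carried as triisopropylsilyl ethers up to the last step, so that at the bridging stage only rings A and C offer free, nucleophilic phenol positions. Had they been benzyl ethers like those on rings A and C, they could not have been kept while the latter were freed. The forward step asks only for a fluoride cleavage buffered with acid, under which the methylene bridge should not fragment.

**22 ⇒ 20 + 19 (through 21).** The bond between the bridging CH2 and ring A is cut. The neighbouring option, condensing 19 and 12 with formaldehyde in one pot, would give both symmetrical dimers beside 22. Putting the one-carbon unit on one partner first, as Mannich base 20, makes the coupling directional. The electrophilic carbon is placed on the right half because that half comes from the key step and is the more valuable. It is then the limiting component, and the orcinol-derived 19 can be used in excess and recovered. The forward step has to release ortho-quinone methide 21 from 20 and let ring A of 19 add to it. Rings B and D are silylated and cannot compete.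

**20 ⇒ 12.** The ring C–CH2 bond is cut (Mannich aminomethylation). Ring C of 12 has two equivalent free positions, so no regiochemical question arises; only mono- against bis-substitution needs care.

**12 ⇒ 11 ⇒ 10.** These are functional-group changes: hydrogenolysis of the two benzyl ethers, which leaves the silyl ether on ring D, and oxidation of the carbinol. The tetra-ortho-substituted ketone is thus traced to an alcohol made by a carbonyl addition, where steric demand is easier to meet than in an acylation.

**10 ⇒ 5 + 6 + 3 (through 7, 8, 9).** Two bonds on ring D are cut at once: C6'–CH3 and C1'–carbinol carbon. This is preferred to cutting only the aryl–carbinol bond, which would call for a ring D halide carrying methyl, methoxy and silyloxy groups in the right places, and halogenation of orcinol monomethyl ether derivatives is not regiochemically clean. Fluoroarene 5 already has the methoxy group and the masked para oxygen differentiated, so the ortho-OMe/para-OH problem of ring D never arises. The forward reaction needs lithiation between F and OMe (7), loss of LiF to aryne 8, addition of methyl from 6 remote from OMe to give arylmagnesium 9, and addition of 9 to aldehyde 3.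

**19 ⇒ 18 ⇒ 17 ⇒ 15 + 3 (through 16).** After the same two functional-group changes, the ring B–carbinol bond is cut. Ring B has two oxygens of the same kind, so an aryne is not needed. Bromide 15 gives aryllithium 16 by exchange, and the same aldehyde 3 serves as electrophile, so one building block supplies rings A and C.

**15 ⇒ 14 ⇒ 13; 5 ⇒ 4; 3 ⇒ 2 ⇒ 1.** Bromide 15 comes from orcinol 13 by silylation and bromination at the position ortho to methyl and para to one silyloxy group; the site between the two silyloxy groups is blocked. Fluoroarene 5 is the silyl ether of commercial 4. Aldehyde 3 comes from 2,4,6-trihydroxybenzaldehyde 1 by methylation of the para hydroxyl (2) and benzylation of the two chelated ortho hydroxyls.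

## Roads not taken

**Alternative 1:** Ring A would be built last by a [3+3] annulation. The 1,3-bis(trimethylsilyloxy)diene A1 already carries the protected ring B on one end and the arylmethyl group of the complete right half on the other. Condensation with malonyl dichloride A2 at both nucleophilic carbons would close ring A as the free triol A3. Its real merit is that the bridge is in place before ring A exists, so no cross-coupling of two similar phenols is needed and neither symmetrical dimers nor oligomers can form. In this respect it is better than the chosen plan, whose bridging step is its least certain operation after the key step. Against it, A1 requires the whole right-hand benzophenone to be homologated into a diketone chain, so the route becomes long and linear, and the construction of ring D is left unsolved. Acid chlorides tend to acylate silyl dienol ethers on oxygen as well as carbon, so pyranone formation would compete with carbocyclization. The triol A3 then needs one selective O-methylation. The chosen plan sets convergence against this: one aldehyde, 3, feeds both halves, ring D is solved in one step, and the bridging selectivity is handled by masking rings B and D and using the cheaper partner in excess.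

**Alternative 2:** Ring D would be grown as a spiro ring on a benzofuranone. Benzofuranone A4 would add twice, under catalytic KOtBu, to methoxy ynone A5 to give the spiro enedione A6. A6 would then be dehydrogenated and its spiro C–O bond cleaved reductively to release the benzophenone with ring D aromatic. The merits are that the methoxy, methyl and oxygen pattern of ring D is fixed without ambiguity by the acceptor, and that the hindered ring C–carbonyl bond is present from the start in A4. No addition of a crowded aryl–metal to a crowded aldehyde and no carbinol oxidation are needed, and on this point the alternative is the safer one. Its weak points are that two stereocentres are made only to be destroyed, that two redox operations (dehydrogenation and reductive ring opening) separate A6 from the benzophenone, that A5 is a sensitive multi-step reagent, and that A4 itself needs a phloroglucinol with three differently treated oxygens. The chosen plan reaches the same ring D benzophenone in three operations from 5 and 3 with no redox detour beyond one alcohol oxidation, and uses the same aldehyde for the left half, which the spiro route does not serve.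

**Alternative 3:** Ring D would be assembled as a cyclohexane-1,3-dione. tert-Butyl acetoacetate A7 would add to the aroyl butenoate A8 and then close onto the methyl ester to give A9. A9 would have to lose its tert-butyl ester, be dehydrogenated to the resorcinol, and be methylated at one oxygen only. The reagents are cheap and no cryogenic organometallic step is needed, which is an advantage on scale. The weak points are structural. The oxygen that must be methylated ends up ortho to the ketone and chelated, the one that must stay free is para and more acidic, so the final methylation runs against the inherent order. The aromatization adds an oxidation, and A8 is itself a crowded, isomerizable Knoevenagel-type compound. The chosen plan has the methoxy group in place before ring D is elaborated and never has to tell the two oxygens apart; it pays with one low-temperature organometallic step.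

Key step: step 4

Remark on the chemistry: the target carries no stereodescriptor and is treated as achiral, the aryl–carbonyl axes being taken as freely rotating.

## Route

Step 1
Reactants: 1 2,4,6-trihydroxybenzaldehyde
Product: 2 2,6-dihydroxy-4-methoxybenzaldehyde
Conditions: Me2SO4 (1.0 equiv), K2CO3 (1.0 equiv), acetone, 0 °C → rt
Reagents that add atoms: dimethyl sulfate, COS(=O)(=O)OC
Why: Williamson ether synthesis; the 4-hydroxyl is the most acidic and the only one not hydrogen-bonded to the formyl group, so one equivalent of base and a hard methylating agent should O-methylate there first, and over-methylated material should be separable.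

Step 2
Reactants: 2 2,6-dihydroxy-4-methoxybenzaldehyde
Product: 3 2,6-bis(benzyloxy)-4-methoxybenzaldehyde
Conditions: BnBr (2.5 equiv), K2CO3 (3 equiv), DMF, 60 °C
Reagents that add atoms: benzyl bromide, BrCc1ccccc1
Why: Williamson ether synthesis; the chelated ortho phenols need warming in DMF but alkylate cleanly on oxygen, and the aldehyde has no enolizable position.

Step 3
Reactants: 4 3-fluoro-5-methoxyphenol
Product: 5 1-fluoro-3-methoxy-5-(triisopropylsilyloxy)benzene
Conditions: TIPSCl (1.1 equiv), imidazole (2 equiv), DMF, rt
Reagents that add atoms: chlorotriisopropylsilane, CC(C)[Si](Cl)(C(C)C)C(C)C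
Why: Standard silylation of a phenol; the bulky, non-coordinating silyl ether is chosen so that it neither directs nor tolerates lithiation next to it in step 4.

Step 4
Reactants: 5 1-fluoro-3-methoxy-5-(triisopropylsilyloxy)benzene, 6 methylmagnesium bromide, 3 2,6-bis(benzyloxy)-4-methoxybenzaldehyde
Product: 10 racemic [2,6-bis(benzyloxy)-4-methoxyphenyl][2-methoxy-6-methyl-4-(triisopropylsilyloxy)phenyl]methanol, via aryllithium 7 (not isolated), via aryne 8 (not isolated), via arylmagnesium bromide 9 (not isolated)
Conditions: n-BuLi (1.05 equiv), THF, −78 °C; MeMgBr (1.5 equiv), −78 °C → rt; then 3 (1.8 equiv), 0 °C → rt; aq NH4Cl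
Reagents that add atoms: none
Why: n-BuLi should remove the proton of 5 that lies between F and OMe (directed ortho-lithiation), since this is the only site acidified by two flanking heteroatoms and the triisopropylsilyloxy group shields its own neighbours, giving 7. On warming with MeMgBr present, 7 loses LiF to give aryne 8. The methyl group adds to the aryne carbon meta to OMe, because the σ-withdrawing methoxy group polarizes the strained bond so that the new carbanion sits next to oxygen, where it is stabilized inductively and by O–Mg coordination; this gives arylmagnesium 9 with CH3 and Mg on neighbouring carbons. Species 9 then adds to the formyl group of 3 (Grignard 1,2-addition), which cannot enolize and whose ortho benzyloxy groups can chelate magnesium. The closest known reaction type is the three-component aryne coupling of an ortho-lithiated fluoroarene, a Grignard reagent and a carbonyl electrophile, used to make 2-alkyl-6-alkoxyaryl carbonyl compounds. No ring is closed, and the carbinol carbon is formed without control as the racemate, which is immaterial because step 5 converts it into a ketone. Three selectivities are needed: the site of lithiation and the direction of methyl addition, both secured by the substrate as described, and competition between surplus 6 and 9 for the aldehyde, handled by limiting the excess of 6 and supplying extra 3, the methyl carbinol by-product being separable.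

Step 5
Reactants: 10 racemic [2,6-bis(benzyloxy)-4-methoxyphenyl][2-methoxy-6-methyl-4-(triisopropylsilyloxy)phenyl]methanol
Product: 11 [2,6-bis(benzyloxy)-4-methoxyphenyl][2-methoxy-6-methyl-4-(triisopropylsilyloxy)phenyl]methanone
Conditions: Dess–Martin periodinane (1.5 equiv), NaHCO3, CH2Cl2, 0 °C → rt
Reagents that add atoms: none
Why: Dess–Martin oxidation of a secondary benzylic alcohol; the buffer keeps the acid-labile, doubly electron-rich benzhydrol from ionizing, and benzyl and silyl ethers are inert.

Step 6
Reactants: 11 [2,6-bis(benzyloxy)-4-methoxyphenyl][2-methoxy-6-methyl-4-(triisopropylsilyloxy)phenyl]methanone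
Product: 12 (2,6-dihydroxy-4-methoxyphenyl)[2-methoxy-6-methyl-4-(triisopropylsilyloxy)phenyl]methanone
Conditions: H2 (1 atm), 10% Pd/C, EtOAc, rt
Reagents that add atoms: none
Why: Hydrogenolysis of aryl benzyl ethers; the aryl silyl ether is untouched and the twisted, tetra-ortho-substituted ketone should resist reduction in a neutral solvent at atmospheric pressure.

Step 7
Reactants: 13 orcinol (5-methylbenzene-1,3-diol)
Product: 14 1-methyl-3,5-bis(triisopropylsilyloxy)benzene
Conditions: TIPSCl (2.3 equiv), imidazole (4 equiv), DMF, rt → 40 °C
Reagents that add atoms: chlorotriisopropylsilane, CC(C)[Si](Cl)(C(C)C)C(C)C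
Why: Standard silylation of both phenols of anhydrous orcinol.

Step 8
Reactants: 14 1-methyl-3,5-bis(triisopropylsilyloxy)benzene
Product: 15 2-bromo-1-methyl-3,5-bis(triisopropylsilyloxy)benzene
Conditions: NBS (1.0 equiv), MeCN, 0 °C → rt, dark
Reagents that add atoms: N-bromosuccinimide, O=C1CCC(=O)N1Br
Why: Electrophilic aromatic bromination; attack should occur para to one silyloxy group and ortho to methyl, the position between the two bulky silyloxy groups being blocked, and polar conditions in the dark avoid benzylic bromination.

Step 9
Reactants: 15 2-bromo-1-methyl-3,5-bis(triisopropylsilyloxy)benzene, 3 2,6-bis(benzyloxy)-4-methoxybenzaldehyde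
Product: 17 racemic [2,6-bis(benzyloxy)-4-methoxyphenyl][2-methyl-4,6-bis(triisopropylsilyloxy)phenyl]methanol, via aryllithium 16 (not isolated)
Conditions: n-BuLi (1.05 equiv), THF, −78 °C; then 3 (1.1 equiv), −78 → −40 °C; aq NH4Cl
Reagents that add atoms: none
Why: Bromine–lithium exchange followed by 1,2-addition to a non-enolizable aldehyde; kept at −78 °C, the ortho-silyloxy aryllithium should be trapped before silyl migration from oxygen to carbon can set in, and the stereocentre is formed racemic and removed in step 10.

Step 10
Reactants: 17 racemic [2,6-bis(benzyloxy)-4-methoxyphenyl][2-methyl-4,6-bis(triisopropylsilyloxy)phenyl]methanol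
Product: 18 [2,6-bis(benzyloxy)-4-methoxyphenyl][2-methyl-4,6-bis(triisopropylsilyloxy)phenyl]methanone
Conditions: Dess–Martin periodinane (1.5 equiv), NaHCO3, CH2Cl2, 0 °C → rt
Reagents that add atoms: none
Why: Dess–Martin oxidation as in step 5, buffered for the same reason.

Step 11
Reactants: 18 [2,6-bis(benzyloxy)-4-methoxyphenyl][2-methyl-4,6-bis(triisopropylsilyloxy)phenyl]methanone
Product: 19 (2,6-dihydroxy-4-methoxyphenyl)[2-methyl-4,6-bis(triisopropylsilyloxy)phenyl]methanone
Conditions: H2 (1 atm), 10% Pd/C, EtOAc, rt
Reagents that add atoms: none
Why: Hydrogenolysis of the two benzyl ethers as in step 6; both silyl ethers on ring B stay in place.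

Step 12
Reactants: 12 (2,6-dihydroxy-4-methoxyphenyl)[2-methoxy-6-methyl-4-(triisopropylsilyloxy)phenyl]methanone
Product: 20 {3-[(dimethylamino)methyl]-2,6-dihydroxy-4-methoxyphenyl}[2-methoxy-6-methyl-4-(triisopropylsilyloxy)phenyl]methanone
Conditions: Me2N=CH2+ I− (1.0 equiv), CH2Cl2, 0 °C → rt; cold aq NaHCO3
Reagents that add atoms: dimethylmethylideneammonium iodide, C=[N+](C)C.[I-]
Why: Mannich aminomethylation of a phenol with a preformed iminium salt; only ring C carries free phenols and its two open positions are equivalent, and the first product forms as an ammonium salt that is deactivated toward a second substitution.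

Step 13
Reactants: 20 {3-[(dimethylamino)methyl]-2,6-dihydroxy-4-methoxyphenyl}[2-methoxy-6-methyl-4-(triisopropylsilyloxy)phenyl]methanone, 19 (2,6-dihydroxy-4-methoxyphenyl)[2-methyl-4,6-bis(triisopropylsilyloxy)phenyl]methanone
Product: 22 [3-({2,4-dihydroxy-6-methoxy-3-[2-methoxy-6-methyl-4-(triisopropylsilyloxy)benzoyl]phenyl}methyl)-2,6-dihydroxy-4-methoxyphenyl][2-methyl-4,6-bis(triisopropylsilyloxy)phenyl]methanone, via ortho-quinone methide 21 (not isolated)
Conditions: 19 (2.5 equiv), 1,4-dioxane, 90 °C, slow addition of 20, N2 stream
Reagents that add atoms: none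
Why: Thermal loss of Me2NH from the phenolic Mannich base gives ortho-quinone methide 21, which is captured by conjugate (Friedel–Crafts-type) addition of ring A of 19 at its position between OH and OMe; rings B and D are silylated and cannot compete, and the excess of 19 with slow addition of 20 should suppress self-condensation.

Step 14
Reactants: 22 [3-({2,4-dihydroxy-6-methoxy-3-[2-methoxy-6-methyl-4-(triisopropylsilyloxy)benzoyl]phenyl}methyl)-2,6-dihydroxy-4-methoxyphenyl][2-methyl-4,6-bis(triisopropylsilyloxy)phenyl]methanone
Product: 23 [3-({2,4-dihydroxy-3-(4-hydroxy-2-methoxy-6-methylbenzoyl)-6-methoxyphenyl}methyl)-2,6-dihydroxy-4-methoxyphenyl](2,4-dihydroxy-6-methylphenyl)methanone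
Conditions: Bu4NF (3.5 equiv), AcOH (3.5 equiv), THF, 0 °C → rt
Reagents that add atoms: none
Why: Fluoride cleavage of three aryl silyl ethers; buffering with AcOH keeps the medium close to neutral, so the polyphenol should not be oxidized and the methylene bridge should not fragment.

## Compound list

1 | 2,4,6-trihydroxybenzaldehyde | O=Cc1c(O)cc(O)cc1O | starting material
2 | 2,6-dihydroxy-4-methoxybenzaldehyde | COc1cc(O)c(C=O)c(O)c1 | intermediate
3 | 2,6-bis(benzyloxy)-4-methoxybenzaldehyde | COc1cc(OCc2ccccc2)c(C=O)c(OCc2ccccc2)c1 | intermediate
4 | 3-fluoro-5-methoxyphenol | COc1cc(O)cc(F)c1 | starting material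
5 | 1-fluoro-3-methoxy-5-(triisopropylsilyloxy)benzene | COc1cc(F)cc(O[Si](C(C)C)(C(C)C)C(C)C)c1 | intermediate
6 | methylmagnesium bromide | C[Mg]Br | starting material
7 | [2-fluoro-6-methoxy-4-(triisopropylsilyloxy)phenyl]lithium | COc1cc(O[Si](C(C)C)(C(C)C)C(C)C)cc(F)c1[Li] | intermediate
8 | 3-methoxy-5-(triisopropylsilyloxy)benzyne | COC1=CC(O[Si](C(C)C)(C(C)C)C(C)C)=CC#C1 | intermediate
9 | [2-methoxy-6-methyl-4-(triisopropylsilyloxy)phenyl]magnesium bromide | COc1cc(O[Si](C(C)C)(C(C)C)C(C)C)cc(C)c1[Mg]Br | intermediate
10 | racemic [2,6-bis(benzyloxy)-4-methoxyphenyl][2-methoxy-6-methyl-4-(triisopropylsilyloxy)phenyl]methanol | COc1cc(OCc2ccccc2)c(C(O)c2c(C)cc(O[Si](C(C)C)(C(C)C)C(C)C)cc2OC)c(OCc2ccccc2)c1 | intermediate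
11 | [2,6-bis(benzyloxy)-4-methoxyphenyl][2-methoxy-6-methyl-4-(triisopropylsilyloxy)phenyl]methanone | COc1cc(OCc2ccccc2)c(C(=O)c2c(C)cc(O[Si](C(C)C)(C(C)C)C(C)C)cc2OC)c(OCc2ccccc2)c1 | intermediate
12 | (2,6-dihydroxy-4-methoxyphenyl)[2-methoxy-6-methyl-4-(triisopropylsilyloxy)phenyl]methanone | COc1cc(O)c(C(=O)c2c(C)cc(O[Si](C(C)C)(C(C)C)C(C)C)cc2OC)c(O)c1 | intermediate
13 | orcinol (5-methylbenzene-1,3-diol) | Cc1cc(O)cc(O)c1 | starting material
14 | 1-methyl-3,5-bis(triisopropylsilyloxy)benzene | Cc1cc(O[Si](C(C)C)(C(C)C)C(C)C)cc(O[Si](C(C)C)(C(C)C)C(C)C)c1 | intermediate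
15 | 2-bromo-1-methyl-3,5-bis(triisopropylsilyloxy)benzene | Cc1cc(O[Si](C(C)C)(C(C)C)C(C)C)cc(O[Si](C(C)C)(C(C)C)C(C)C)c1Br | intermediate
16 | [2-methyl-4,6-bis(triisopropylsilyloxy)phenyl]lithium | Cc1cc(O[Si](C(C)C)(C(C)C)C(C)C)cc(O[Si](C(C)C)(C(C)C)C(C)C)c1[Li] | intermediate
17 | racemic [2,6-bis(benzyloxy)-4-methoxyphenyl][2-methyl-4,6-bis(triisopropylsilyloxy)phenyl]methanol | COc1cc(OCc2ccccc2)c(C(O)c2c(C)cc(O[Si](C(C)C)(C(C)C)C(C)C)cc2O[Si](C(C)C)(C(C)C)C(C)C)c(OCc2ccccc2)c1 | intermediate
18 | [2,6-bis(benzyloxy)-4-methoxyphenyl][2-methyl-4,6-bis(triisopropylsilyloxy)phenyl]methanone | COc1cc(OCc2ccccc2)c(C(=O)c2c(C)cc(O[Si](C(C)C)(C(C)C)C(C)C)cc2O[Si](C(C)C)(C(C)C)C(C)C)c(OCc2ccccc2)c1 | intermediate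
19 | (2,6-dihydroxy-4-methoxyphenyl)[2-methyl-4,6-bis(triisopropylsilyloxy)phenyl]methanone | COc1cc(O)c(C(=O)c2c(C)cc(O[Si](C(C)C)(C(C)C)C(C)C)cc2O[Si](C(C)C)(C(C)C)C(C)C)c(O)c1 | intermediate
20 | {3-[(dimethylamino)methyl]-2,6-dihydroxy-4-methoxyphenyl}[2-methoxy-6-methyl-4-(triisopropylsilyloxy)phenyl]methanone | COc1cc(O)c(C(=O)c2c(C)cc(O[Si](C(C)C)(C(C)C)C(C)C)cc2OC)c(O)c1CN(C)C | intermediate
21 | 3-hydroxy-5-methoxy-2-[2-methoxy-6-methyl-4-(triisopropylsilyloxy)benzoyl]-6-methylidenecyclohexa-2,4-dien-1-one | C=C1C(OC)=CC(O)=C(C(=O)c2c(C)cc(O[Si](C(C)C)(C(C)C)C(C)C)cc2OC)C1=O | intermediate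
22 | [3-({2,4-dihydroxy-6-methoxy-3-[2-methoxy-6-methyl-4-(triisopropylsilyloxy)benzoyl]phenyl}methyl)-2,6-dihydroxy-4-methoxyphenyl][2-methyl-4,6-bis(triisopropylsilyloxy)phenyl]methanone | COc1cc(O)c(C(=O)c2c(C)cc(O[Si](C(C)C)(C(C)C)C(C)C)cc2O[Si](C(C)C)(C(C)C)C(C)C)c(O)c1Cc1c(OC)cc(O)c(C(=O)c2c(C)cc(O[Si](C(C)C)(C(C)C)C(C)C)cc2OC)c1O | intermediate
23 | [3-({2,4-dihydroxy-3-(4-hydroxy-2-methoxy-6-methylbenzoyl)-6-methoxyphenyl}methyl)-2,6-dihydroxy-4-methoxyphenyl](2,4-dihydroxy-6-methylphenyl)methanone | COc1cc(O)c(C(=O)c2c(C)cc(O)cc2O)c(O)c1Cc1c(OC)cc(O)c(C(=O)c2c(C)cc(O)cc2OC)c1O | target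

## Step count and least certain steps

Total: 14 steps. Longest linear sequence: 8 steps (steps 1, 2, 4, 5, 6, 12, 13, 14).

**Step 4 (key step).** Two things are most likely to go wrong. First, methyl is among the least reactive Grignard nucleophiles toward arynes, so aryne 8 may be consumed by addition of still-unreacted 7 (biaryl formation) or by decomposition before carbomagnesiation. Second, surplus 6 competes with the doubly ortho-substituted 9 for the crowded aldehyde, so 9 may simply be protonated on work-up. Fallback, setting out from 5 and coming back at 10: the aryne is generated as before but in a large excess of MeMgBr, which no longer has to be balanced against an aldehyde, and the mixture is quenched with iodine to give 2-iodo-1-methoxy-3-methyl-5-(triisopropylsilyloxy)benzene F1. Purified F1 then undergoes iodine–lithium exchange (n-BuLi, THF, −78 °C), and the aryllithium, more nucleophilic than 9 and free of methyl Grignard, adds to 3 to give 10.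

**Step 13.** Quinone methide 21 does not discriminate strongly between similar phenols: capture by a second molecule of 20 (one open ring position) or by product 22 (two open positions) leads to oligomers. Reversible fragmentation of the new diarylmethane in the amine-containing medium could also scramble it toward symmetrical dimers. Fallback, setting out from 19 and coming back at 22: the roles of the halves and the mode of activation are changed. Compound 19 is aminomethylated as in step 12 to {3-[(dimethylamino)methyl]-2,6-dihydroxy-4-methoxyphenyl}[2-methyl-4,6-bis(triisopropylsilyloxy)phenyl]methanone F2 and N-methylated with MeI to the trimethylammonium iodide F3. F3 is stable until base is added and releases its quinone methide at room temperature; it is added slowly to 12 and iPr2NEt in MeCN, so that the coupling runs without heating, to give 22.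

**Step 1.** Discrimination among the three hydroxyls may be incomplete: over-methylation to the 2,4-dimethyl ether, methylation at an ortho hydroxyl, or C-methylation of the phloroglucinol anion. Fallback, coming back at 2: the formyl group is introduced after the oxygen pattern is fixed. This fallback does not set out from 1 but replaces it by commercial 5-methoxyresorcinol F4. Treatment with MOMCl and iPr2NEt gives 1-methoxy-3,5-bis(methoxymethoxy)benzene F5. Directed ortho-lithiation between the two acetal oxygens (n-BuLi, THF, 0 °C) and quenching with DMF give 4-methoxy-2,6-bis(methoxymethoxy)benzaldehyde F6, and HCl in MeOH removes both acetals to give 2.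

**Step 9.** Aryllithium 16 carries a silyloxy group next to the carbanion. Anionic migration of silicon from oxygen to carbon, or slow addition to the crowded aldehyde with protonation on work-up, may erode the step. Fallback, setting out from 13 and coming back at 18: ring B is carried through the carbon–carbon bond formation as its bis(methoxymethyl) ether, which stabilizes the neighbouring carbanion by chelation. Orcinol 13 gives 1,3-bis(methoxymethoxy)-5-methylbenzene F7 (MOMCl, iPr2NEt) and then 2-bromo-1,5-bis(methoxymethoxy)-3-methylbenzene F8 (NBS, MeCN). Bromine–lithium exchange and addition to 3 give racemic [2,6-bis(benzyloxy)-4-methoxyphenyl][2,4-bis(methoxymethoxy)-6-methylphenyl]methanol F9, and Dess–Martin oxidation gives the ketone [2,6-bis(benzyloxy)-4-methoxyphenyl][2,4-bis(methoxymethoxy)-6-methylphenyl]methanone F10. HCl in MeOH frees ring B to give [2,6-bis(benzyloxy)-4-methoxyphenyl](2,4-dihydroxy-6-methylphenyl)methanone F11, and TIPSOTf with 2,6-lutidine gives 18.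

## Further compounds

F1 | step 4 | 2-iodo-1-methoxy-3-methyl-5-(triisopropylsilyloxy)benzene | COc1cc(O[Si](C(C)C)(C(C)C)C(C)C)cc(C)c1I
F2 | step 13 | {3-[(dimethylamino)methyl]-2,6-dihydroxy-4-methoxyphenyl}[2-methyl-4,6-bis(triisopropylsilyloxy)phenyl]methanone | COc1cc(O)c(C(=O)c2c(C)cc(O[Si](C(C)C)(C(C)C)C(C)C)cc2O[Si](C(C)C)(C(C)C)C(C)C)c(O)c1CN(C)C
F3 | step 13 | ({2,4-dihydroxy-6-methoxy-3-[2-methyl-4,6-bis(triisopropylsilyloxy)benzoyl]phenyl}methyl)trimethylammonium iodide | COc1cc(O)c(C(=O)c2c(C)cc(O[Si](C(C)C)(C(C)C)C(C)C)cc2O[Si](C(C)C)(C(C)C)C(C)C)c(O)c1C[N+](C)(C)C.[I-]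
F4 | step 1 | 5-methoxyresorcinol | COc1cc(O)cc(O)c1
F5 | step 1 | 1-methoxy-3,5-bis(methoxymethoxy)benzene | COCOc1cc(OC)cc(OCOC)c1
F6 | step 1 | 4-methoxy-2,6-bis(methoxymethoxy)benzaldehyde | COCOc1cc(OC)cc(OCOC)c1C=O
F7 | step 9 | 1,3-bis(methoxymethoxy)-5-methylbenzene | Cc1cc(OCOC)cc(OCOC)c1
F8 | step 9 | 2-bromo-1,5-bis(methoxymethoxy)-3-methylbenzene | Cc1cc(OCOC)cc(OCOC)c1Br
F9 | step 9 | racemic [2,6-bis(benzyloxy)-4-methoxyphenyl][2,4-bis(methoxymethoxy)-6-methylphenyl]methanol | COc1cc(OCc2ccccc2)c(C(O)c2c(C)cc(OCOC)cc2OCOC)c(OCc2ccccc2)c1
F10 | step 9 | [2,6-bis(benzyloxy)-4-methoxyphenyl][2,4-bis(methoxymethoxy)-6-methylphenyl]methanone | COc1cc(OCc2ccccc2)c(C(=O)c2c(C)cc(OCOC)cc2OCOC)c(OCc2ccccc2)c1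
F11 | step 9 | [2,6-bis(benzyloxy)-4-methoxyphenyl](2,4-dihydroxy-6-methylphenyl)methanone | COc1cc(OCc2ccccc2)c(C(=O)c2c(C)cc(O)cc2O)c(OCc2ccccc2)c1
A1 | alternative 1 | 1,3-bis(trimethylsilyloxy)diene carrying the 2,4-bis(benzyloxy)-6-methylphenyl group at C1 and the protected right-hand arylmethyl group at C4 (double-bond geometry not specified) | C[Si](C)(C)OC(=CC(O[Si](C)(C)C)=CCc1c(OC)cc(OCc2ccccc2)c(C(=O)c2c(C)cc(OCc3ccccc3)cc2OC)c1OCc1ccccc1)c1c(C)cc(OCc2ccccc2)cc1OCc1ccccc1
A2 | alternative 1 | malonyl dichloride | O=C(Cl)CC(=O)Cl
A3 | alternative 1 | full skeleton with ring A as free triol and the other phenols benzylated | Oc1cc(O)c(C(=O)c2c(C)cc(OCc3ccccc3)cc2OCc2ccccc2)c(O)c1Cc1c(OC)cc(OCc2ccccc2)c(C(=O)c2c(C)cc(OCc3ccccc3)cc2OC)c1OCc1ccccc1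
A4 | alternative 2 | 4-(benzyloxy)-6-methoxybenzofuran-3(2H)-one | COc1cc(OCc2ccccc2)c2c(c1)OCC2=O
A5 | alternative 2 | (E)-1-methoxyhex-4-en-1-yn-3-one | COC#CC(=O)/C=C/C
A6 | alternative 2 | racemic 4-(benzyloxy)-2',6-dimethoxy-6'-methylgris-2'-ene-3,4'-dione (one enantiomer drawn) | C[C@@H]1CC(=O)C=C(OC)[C@@]12Oc1cc(OC)cc(OCc3ccccc3)c1C2=O
A7 | alternative 3 | tert-butyl acetoacetate | CC(=O)CC(=O)OC(C)(C)C
A8 | alternative 3 | methyl 2-[2,6-bis(benzyloxy)-4-methoxybenzoyl]but-2-enoate | CC=C(C(=O)OC)C(=O)c1c(OCc2ccccc2)cc(OC)cc1OCc1ccccc1
A9 | alternative 3 | tert-butyl 3-[2,6-bis(benzyloxy)-4-methoxybenzoyl]-2-methyl-4,6-dioxocyclohexane-1-carboxylate (mixture of epimers and enol forms) | CC1C(C(=O)OC(C)(C)C)C(=O)CC(=O)C1C(=O)c1c(OCc2ccccc2)cc(OC)cc1OCc1ccccc1
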